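**Retrosynthetic overview**

1. The target comes from a fully protected precursor by thiolate cleavage of two aryl methyl ethers and acid removal of one MOM group; the C4 prenyl group comes from Stille coupling of a benzofuran-4-yl triflate.
2. The underlying 7-methoxybenzofuran-4-ol comes from a Dötz benzannulation of the 2-furyl(methoxy)carbene chromium complex, the ring-A pent-4-ynyl arene and one CO ligand. The strategy rests on the benzo ring of the benzofuran (C3a, C4, C5, C6, C7, C7a): oxygen on C7, carbon on C4 and C5, hydrogen on C6. That is the 4,7-dioxygenated, 5-substituted ring this three-component union gives, with C7–C6, C5–C4 and C4–C3a as the new bonds.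
3. The ring-A alkyne comes from copper-catalysed coupling of an aryl Grignard reagent with a silyl-capped iodopentyne; its 1,1-dimethylallyl group comes from aromatic Claisen rearrangement of the prenyl ether of 4-bromo-3-methoxyphenol.
4. The carbene complex comes from furan, Cr(CO)6 and methyl triflate.
5. Ring order: ring A and the furan ring are bought; the only ring made is the benzo ring of the benzofuran, closed in the key step.

Key step: step 7

Assumption: (5-iodopent-1-yn-1-yl)trimethylsilane and tributyl(3-methylbut-2-en-1-yl)stannane are bought, and the ring-A oxygen beside the chain is carried as the methyl ether of the commercial bromophenol and cleaved together with the C7 methyl ether.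

**Route**

Step 1
Reactants: 1 4-bromo-3-methoxyphenol; 2 prenyl bromide (1-bromo-3-methylbut-2-ene)
Product: 3 1-bromo-2-methoxy-4-[(3-methylbut-2-en-1-yl)oxy]benzene
Conditions: K2CO3, acetone, reflux
Reagents that add atoms: none
Why: Williamson ether synthesis, in which the phenoxide attacks the primary allylic bromide by SN2 at CH2 and so gives the O-prenyl ether without allyl transposition.

Step 2
Reactants: 3 1-bromo-2-methoxy-4-[(3-methylbut-2-en-1-yl)oxy]benzene
Product: 5 4-bromo-5-methoxy-2-(2-methylbut-3-en-2-yl)phenol, via cyclohexadienone 4 (not isolated)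
Conditions: Eu(fod)3 (10 mol %), CHCl3, 60 °C
Reagents that add atoms: none
Why: Aromatic Claisen rearrangement, whose [3,3] shift inverts the prenyl group to 1,1-dimethylallyl at the open ortho carbon para to OMe (the other ortho carbon lies between two oxygens and is too crowded to take a quaternary carbon), after which dienone 4 tautomerises to the phenol.

Step 3
Reactants: 5 4-bromo-5-methoxy-2-(2-methylbut-3-en-2-yl)phenol
Product: 6 1-bromo-2-methoxy-4-(methoxymethoxy)-5-(2-methylbut-3-en-2-yl)benzene
Conditions: NaH, MOMCl, THF–DMF, 0 °C → rt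
Reagents that add atoms: chloromethyl methyl ether, COCCl
Why: O-alkylation of the sodium phenoxide by the α-chloro ether (MOM acetal protection), with NaH chosen because the phenol sits beside the quaternary carbon.

Step 4
Reactants: 6 1-bromo-2-methoxy-4-(methoxymethoxy)-5-(2-methylbut-3-en-2-yl)benzene; 7 (5-iodopent-1-yn-1-yl)trimethylsilane
Product: 9 trimethyl{5-[2-methoxy-4-(methoxymethoxy)-5-(2-methylbut-3-en-2-yl)phenyl]pent-1-yn-1-yl}silane, via aryl Grignard reagent 8 (not isolated)
Conditions: Mg, THF, reflux; then 7, Li2CuCl4 (5 mol %), THF, 0 °C → rt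
Reagents that add atoms: none
Why: Grignard formation followed by a copper-catalysed Kochi-type sp2–sp3 cross-coupling with the primary alkyl iodide, conditions under which the silyl-capped alkyne, the acetal and the terminal alkene are inert.

Step 5
Reactants: 9 trimethyl{5-[2-methoxy-4-(methoxymethoxy)-5-(2-methylbut-3-en-2-yl)phenyl]pent-1-yn-1-yl}silane
Product: 10 1-methoxy-5-(methoxymethoxy)-4-(2-methylbut-3-en-2-yl)-2-(pent-4-yn-1-yl)benzene
Conditions: K2CO3 (cat.), MeOH, rt
Reagents that add atoms: none
Why: Base-catalysed protodesilylation, in which methoxide attacks silicon and the acetylide is protonated by methanol, leaving every other group untouched.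

Step 6
Reactants: 11 furan; 12 chromium hexacarbonyl
Product: 15 pentacarbonyl[(furan-2-yl)(methoxy)methylidene]chromium, via 2-furyllithium 13 (not isolated), via lithium acyl chromate 14 (not isolated)
Conditions: n-BuLi, THF, −78 → 0 °C; Cr(CO)6, 0 °C → rt; then MeOTf, CH2Cl2, 0 °C → rt
Reagents that add atoms: methyl trifluoromethanesulfonate, COS(=O)(=O)C(F)(F)F
Why: Fischer carbene synthesis, that is α-lithiation of furan, addition of the organolithium to a CO ligand and O-methylation of the resulting acyl chromate by a hard methylating agent.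

Step 7
Reactants: 15 pentacarbonyl[(furan-2-yl)(methoxy)methylidene]chromium; 10 1-methoxy-5-(methoxymethoxy)-4-(2-methylbut-3-en-2-yl)-2-(pent-4-yn-1-yl)benzene
Product: 18 7-methoxy-5-{3-[2-methoxy-4-(methoxymethoxy)-5-(2-methylbut-3-en-2-yl)phenyl]propyl}-1-benzofuran-4-ol, via chromium vinylketene complex 16 (not isolated), via tricarbonylchromium phenol complex 17 (not isolated)
Conditions: THF, 55 °C, Ar, slow addition of 10 to 15; then air, rt
Reagents that add atoms: none
Why: Dötz benzannulation: thermal loss of one CO from 15 lets the terminal alkyne of 10 coordinate and insert into the chromium–carbene bond with its unsubstituted carbon joined to the carbene carbon (C7–C6), and CO insertion then gives the chromium-bound furyl vinylketene 16 (C5–C4). A 6π electrocyclisation of 16 onto furan C3 (C4–C3a) closes the six-membered carbocycle, and tautomerisation gives the 4-hydroxy-7-methoxybenzofuran as its Cr(CO)3 complex 17, from which air releases 18. The closest known reaction type is the benzannulation of 2-furyl(alkoxy)carbene chromium complexes with terminal alkyl alkynes to 5-alkyl-7-alkoxybenzofuran-4-ols. No stereocentre is formed. The step needs a single alkyne orientation, which the steric difference between hydrogen and the CH2 chain secures (the larger group ends beside the CO-derived carbon C4, hydrogen on C6). It also needs the carbene to leave the two isolated alkenes of ring A alone, which is secured by the much faster alkyne insertion at 55 °C and by a tether too long for either alkene to reach the vinylcarbene.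

Step 8
Reactants: 18 7-methoxy-5-{3-[2-methoxy-4-(methoxymethoxy)-5-(2-methylbut-3-en-2-yl)phenyl]propyl}-1-benzofuran-4-ol
Product: 19 7-methoxy-5-{3-[2-methoxy-4-(methoxymethoxy)-5-(2-methylbut-3-en-2-yl)phenyl]propyl}-1-benzofuran-4-yl trifluoromethanesulfonate
Conditions: PhNTf2, Et3N, DMAP (cat.), CH2Cl2, 0 °C → rt
Reagents that add atoms: N-phenylbis(trifluoromethanesulfonimide), O=S(=O)(N(c1ccccc1)S(=O)(=O)C(F)(F)F)C(F)(F)F
Why: O-sulfonylation of the only free phenol to the aryl triflate with a mild triflyl donor that leaves the acetal and both alkenes untouched.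

Step 9
Reactants: 19 7-methoxy-5-{3-[2-methoxy-4-(methoxymethoxy)-5-(2-methylbut-3-en-2-yl)phenyl]propyl}-1-benzofuran-4-yl trifluoromethanesulfonate; 20 tributyl(3-methylbut-2-en-1-yl)stannane
Product: 21 7-methoxy-5-{3-[2-methoxy-4-(methoxymethoxy)-5-(2-methylbut-3-en-2-yl)phenyl]propyl}-4-(3-methylbut-2-en-1-yl)-1-benzofuran
Conditions: Pd(PPh3)4 (10 mol %), LiCl, DMF, 100 °C
Reagents that add atoms: none
Why: Stille coupling, in which zerovalent palladium adds to the aryl triflate, chloride replaces triflate, the prenyl group moves from tin to palladium and reductive elimination takes place through the primary allyl terminus, the terminus that the doubly ortho-substituted aryl group favours, to give the linear prenyl arene.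

Step 10
Reactants: 21 7-methoxy-5-{3-[2-methoxy-4-(methoxymethoxy)-5-(2-methylbut-3-en-2-yl)phenyl]propyl}-4-(3-methylbut-2-en-1-yl)-1-benzofuran
Product: 22 5-{3-[2-hydroxy-4-(methoxymethoxy)-5-(2-methylbut-3-en-2-yl)phenyl]propyl}-4-(3-methylbut-2-en-1-yl)-1-benzofuran-7-ol
Conditions: NaSEt (excess), DMF, 130 °C; then aq. NH4Cl
Reagents that add atoms: none
Why: Thiolate O-demethylation, in which ethanethiolate attacks each O–CH3 carbon by SN2 and frees one phenoxide on each of the two separate rings, while the MOM acetal, the alkenes and the furan offer no comparable electrophilic site.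

Step 11
Reactants: 22 5-{3-[2-hydroxy-4-(methoxymethoxy)-5-(2-methylbut-3-en-2-yl)phenyl]propyl}-4-(3-methylbut-2-en-1-yl)-1-benzofuran-7-ol
Product: 23 4-{3-[7-hydroxy-4-(3-methylbut-2-en-1-yl)-1-benzofuran-5-yl]propyl}-6-(2-methylbut-3-en-2-yl)benzene-1,3-diol (target)
Conditions: HCl (2 M aq.), MeOH, 40 °C
Reagents that add atoms: none
Why: Acid-catalysed acetal cleavage of the MOM ether through an oxocarbenium ion that methanol traps, run in acid dilute enough that neither the neighbouring phenol nor methanol should add across the vinyl or prenyl double bond.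

**Compound list**

1 | 4-bromo-3-methoxyphenol | COc1cc(O)ccc1Br | starting material
2 | prenyl bromide (1-bromo-3-methylbut-2-ene) | CC(C)=CCBr | starting material
3 | 1-bromo-2-methoxy-4-[(3-methylbut-2-en-1-yl)oxy]benzene | COc1cc(OCC=C(C)C)ccc1Br | intermediate
4 | 4-bromo-3-methoxy-6-(2-methylbut-3-en-2-yl)cyclohexa-2,4-dien-1-one (racemic) | O=C1C=C(OC)C(Br)=CC1C(C)(C)C=C | intermediate (not isolated)
5 | 4-bromo-5-methoxy-2-(2-methylbut-3-en-2-yl)phenol | COc1cc(O)c(C(C)(C)C=C)cc1Br | intermediate
6 | 1-bromo-2-methoxy-4-(methoxymethoxy)-5-(2-methylbut-3-en-2-yl)benzene | COCOc1cc(OC)c(Br)cc1C(C)(C)C=C | intermediate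
7 | (5-iodopent-1-yn-1-yl)trimethylsilane | C[Si](C)(C)C#CCCCI | starting material
8 | [2-methoxy-4-(methoxymethoxy)-5-(2-methylbut-3-en-2-yl)phenyl]magnesium bromide | COCOc1cc(OC)c([Mg]Br)cc1C(C)(C)C=C | intermediate (not isolated)
9 | trimethyl{5-[2-methoxy-4-(methoxymethoxy)-5-(2-methylbut-3-en-2-yl)phenyl]pent-1-yn-1-yl}silane | COCOc1cc(OC)c(CCCC#C[Si](C)(C)C)cc1C(C)(C)C=C | intermediate
10 | 1-methoxy-5-(methoxymethoxy)-4-(2-methylbut-3-en-2-yl)-2-(pent-4-yn-1-yl)benzene | COCOc1cc(OC)c(CCCC#C)cc1C(C)(C)C=C | intermediate (key-step precursor)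
11 | furan | c1ccoc1 | starting material
12 | chromium hexacarbonyl | O=C=[Cr](=C=O)(=C=O)(=C=O)(=C=O)=C=O | starting material
13 | 2-furyllithium | [Li]c1ccco1 | intermediate (not isolated)
14 | lithium pentacarbonyl[(furan-2-yl)(oxido)methylidene]chromate | [Li+].[O-]C(c1ccco1)=[Cr](=C=O)(=C=O)(=C=O)(=C=O)=C=O | intermediate (not isolated)
15 | pentacarbonyl[(furan-2-yl)(methoxy)methylidene]chromium | COC(c1ccco1)=[Cr](=C=O)(=C=O)(=C=O)(=C=O)=C=O | intermediate (key-step precursor)
16 | Cr(CO)3 complex of (3E)-4-(furan-2-yl)-4-methoxy-2-{3-[2-methoxy-4-(methoxymethoxy)-5-(2-methylbut-3-en-2-yl)phenyl]propyl}buta-1,3-dien-1-one (π-bound Cr(CO)3 written as a separate fragment) | O=C=C(CCCc1cc(C(C)(C)C=C)c(OCOC)cc1OC)/C=C(/OC)c1ccco1.O=C=[Cr](=C=O)=C=O | intermediate (not isolated)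
17 | Cr(CO)3 complex of phenol 18 (π-bound Cr(CO)3 written as a separate fragment) | COc1cc(CCCc2cc(C(C)(C)C=C)c(OCOC)cc2OC)c(O)c2ccoc12.O=C=[Cr](=C=O)=C=O | intermediate (not isolated)
18 | 7-methoxy-5-{3-[2-methoxy-4-(methoxymethoxy)-5-(2-methylbut-3-en-2-yl)phenyl]propyl}-1-benzofuran-4-ol | COc1cc(CCCc2cc(C(C)(C)C=C)c(OCOC)cc2OC)c(O)c2ccoc12 | intermediate (key-step product)
19 | 7-methoxy-5-{3-[2-methoxy-4-(methoxymethoxy)-5-(2-methylbut-3-en-2-yl)phenyl]propyl}-1-benzofuran-4-yl trifluoromethanesulfonate | COc1cc(CCCc2cc(C(C)(C)C=C)c(OCOC)cc2OC)c(OS(=O)(=O)C(F)(F)F)c2ccoc12 | intermediate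
20 | tributyl(3-methylbut-2-en-1-yl)stannane | CCCC[Sn](CCCC)(CCCC)CC=C(C)C | starting material
21 | 7-methoxy-5-{3-[2-methoxy-4-(methoxymethoxy)-5-(2-methylbut-3-en-2-yl)phenyl]propyl}-4-(3-methylbut-2-en-1-yl)-1-benzofuran | COc1cc(CCCc2cc(C(C)(C)C=C)c(OCOC)cc2OC)c(CC=C(C)C)c2ccoc12 | intermediate
22 | 5-{3-[2-hydroxy-4-(methoxymethoxy)-5-(2-methylbut-3-en-2-yl)phenyl]propyl}-4-(3-methylbut-2-en-1-yl)-1-benzofuran-7-ol | Oc1cc(CCCc2cc(C(C)(C)C=C)c(OCOC)cc2O)c(CC=C(C)C)c2ccoc12 | intermediate
23 | 4-{3-[7-hydroxy-4-(3-methylbut-2-en-1-yl)-1-benzofuran-5-yl]propyl}-6-(2-methylbut-3-en-2-yl)benzene-1,3-diol | C=CC(C)(C)c1cc(CCCc2cc(O)c3occc3c2CC=C(C)C)c(O)cc1O | target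

**Step count**

Total: 11 steps. Longest linear sequence: 10 steps (steps 1–5, then 7–11); step 6 is a one-step side branch.

**Steps most likely to fail**

Step 7 (benzannulation). The vinylcarbene may take up a second alkyne or cyclise without CO insertion, the carbene may be captured by a ring-A alkene, and the electron-rich phenol may be oxidised to the quinone while the chromium is removed in air. The fallback sets out from carbene complex 15 and bromide 6 and comes back at 21. It takes the functionalised partner out of the ring-forming step and joins the halves afterwards by an sp2–sp3 coupling. Complex 15 is heated with commercial 5-chloropent-1-yne in THF to give 5-(3-chloropropyl)-7-methoxy-1-benzofuran-4-ol F1. Triflation with PhNTf2 and Et3N gives 5-(3-chloropropyl)-7-methoxy-1-benzofuran-4-yl trifluoromethanesulfonate F2. Stille coupling with stannane 20 under Pd(PPh3)4 and LiCl gives 5-(3-chloropropyl)-7-methoxy-4-(3-methylbut-2-en-1-yl)-1-benzofuran F3. NaI in acetone converts this to 5-(3-iodopropyl)-7-methoxy-4-(3-methylbut-2-en-1-yl)-1-benzofuran F4. F4 is then coupled with Grignard reagent 8, made from 6 and Mg, under Li2CuCl4 catalysis to give 21.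

Step 9 (prenyl transfer). Oxidative addition and transmetalation at a triflate flanked by two ortho substituents may be slow enough for reduction or hydrolysis of the triflate to take over, and allyl transposition during transfer may deliver the 1,1-dimethylallyl isomer. The fallback sets out from triflate 19 and comes back at 21. It builds the trisubstituted alkene by metathesis instead of transferring it. Stille coupling of 19 with allyltributylstannane, which has no regiochemical ambiguity, gives 4-allyl-7-methoxy-5-{3-[2-methoxy-4-(methoxymethoxy)-5-(2-methylbut-3-en-2-yl)phenyl]propyl}-1-benzofuran F5. Cross-metathesis of F5 with 2-methylbut-2-ene and the second-generation Grubbs catalyst in CH2Cl2 should convert the allyl group into prenyl; the vinyl group on the quaternary carbon of ring A is far slower in metathesis, and the reaction is stopped once the allyl group is consumed.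

Step 2 (Claisen rearrangement). The allyl–oxygen bond may ionise instead of shifting in concert, which would lose the prenyl group or give the linear prenyl phenol by a 1,3-shift, and the product phenol may close onto its own vinyl group under Lewis acid. The fallback sets out from phenol 1 and comes back at 9. It builds the quaternary benzylic carbon by enolate arylation instead of a sigmatropic shift. MOM protection of 1 gives 1-bromo-2-methoxy-4-(methoxymethoxy)benzene F6. Its Grignard reagent, [2-methoxy-4-(methoxymethoxy)phenyl]magnesium bromide F7, is coupled with iodide 7 under Li2CuCl4 catalysis to give trimethyl{5-[2-methoxy-4-(methoxymethoxy)phenyl]pent-1-yn-1-yl}silane F8. NBS in MeCN brominates the position para to OMe and ortho to the MOM ether, giving {5-[5-bromo-2-methoxy-4-(methoxymethoxy)phenyl]pent-1-yn-1-yl}trimethylsilane F9. Palladium-catalysed α-arylation of isobutyraldehyde with F9 ([Pd(allyl)Cl]2, dppf, Cs2CO3, dioxane, 90 °C) gives 2-{4-methoxy-2-(methoxymethoxy)-5-[5-(trimethylsilyl)pent-4-yn-1-yl]phenyl}-2-methylpropanal F10. Wittig methylenation of F10 (Ph3PCH3Br, KOtBu, THF) gives 9.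

**Further compounds**

F1 | step 7 | 5-(3-chloropropyl)-7-methoxy-1-benzofuran-4-ol | COc1cc(CCCCl)c(O)c2ccoc12
F2 | step 7 | 5-(3-chloropropyl)-7-methoxy-1-benzofuran-4-yl trifluoromethanesulfonate | COc1cc(CCCCl)c(OS(=O)(=O)C(F)(F)F)c2ccoc12
F3 | step 7 | 5-(3-chloropropyl)-7-methoxy-4-(3-methylbut-2-en-1-yl)-1-benzofuran | COc1cc(CCCCl)c(CC=C(C)C)c2ccoc12
F4 | step 7 | 5-(3-iodopropyl)-7-methoxy-4-(3-methylbut-2-en-1-yl)-1-benzofuran | COc1cc(CCCI)c(CC=C(C)C)c2ccoc12
F5 | step 9 | 4-allyl-7-methoxy-5-{3-[2-methoxy-4-(methoxymethoxy)-5-(2-methylbut-3-en-2-yl)phenyl]propyl}-1-benzofuran | COc1cc(CCCc2cc(C(C)(C)C=C)c(OCOC)cc2OC)c(CC=C)c2ccoc12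
F6 | step 2 | 1-bromo-2-methoxy-4-(methoxymethoxy)benzene | COCOc1ccc(Br)c(OC)c1
F7 | step 2 | [2-methoxy-4-(methoxymethoxy)phenyl]magnesium bromide | COCOc1ccc([Mg]Br)c(OC)c1
F8 | step 2 | trimethyl{5-[2-methoxy-4-(methoxymethoxy)phenyl]pent-1-yn-1-yl}silane | COCOc1ccc(CCCC#C[Si](C)(C)C)c(OC)c1
F9 | step 2 | {5-[5-bromo-2-methoxy-4-(methoxymethoxy)phenyl]pent-1-yn-1-yl}trimethylsilane | COCOc1cc(OC)c(CCCC#C[Si](C)(C)C)cc1Br
F10 | step 2 | 2-{4-methoxy-2-(methoxymethoxy)-5-[5-(trimethylsilyl)pent-4-yn-1-yl]phenyl}-2-methylpropanal | COCOc1cc(OC)c(CCCC#C[Si](C)(C)C)cc1C(C)(C)C=O
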